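Watch the isomer of the product beside the single product while you repeat these flasks.

    coupling partner + double product ⇌ tris adduct (K1 = 3.6 M⁻¹, k1 = 0.00108 M⁻¹ s⁻¹, Ea1 = 60.0 kJ mol⁻¹, ΔH1 = −44.0 kJ mol⁻¹)
    single product ⇌ isomer of the product (K2 = 8.7, k2 = 4.78 × 10⁻⁴ s⁻¹, Ea2 = 99.0 kJ mol⁻¹, ΔH2 = −25.0 kJ mol⁻¹)
    substrate + coupling partner → single product (k3 = 0.00220 M⁻¹ s⁻¹, Ea3 = 78.0 kJ mol⁻¹)
    coupling partner + single product → double product (k4 = 3.53 × 10⁻⁴ M⁻¹ s⁻¹, Ea4 = 55.0 kJ mol⁻¹)
    (constants at 40 °C)

| flask | substrate | coupling partner | temperature | time |
|---|---|---|---|---|
| Friday's | 0.30 M | 1.50 equiv | 40 °C | 1.0 h |
| Thursday's | 0.30 M | 1.50 equiv | 20 °C | 1.0 h |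
| Wednesday's | 0.30 M | 1.50 equiv | 80 °C | 1.0 h |
| Monday's | 0.30 M | 1.50 equiv | 60 °C | 1.0 h |

- the best flask by amount of single product, in percent of the substrate charged; "all alike" if 1.5 percentage points covers them all (Friday's / Thursday's / Wednesday's / Monday's / all alike)
- amount of single product at the end, in percent of the substrate charged, Friday's
- amount of single product at the end, in percent of the substrate charged, Thursday's
- amount of single product at the end, in percent of the substrate charged, Wednesday's
- amount of single product at the end, in percent of the substrate charged, Monday's

- at 40 °C the constants are as listed, elsewhere as the activation energies and enthalpies make them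

Take Thursday's, the coldest flask, and first ask what each constant is worth there. In Thursday's, an error in the rate constant of substrate + coupling partner passes nearly in proportion into the answer, and an error in its activation energy passes in through that constant, since that step makes the single product, so you need those two well. In Thursday's, the constants of isomerisation and overreaction correct that figure, so they may be rougher. The back step of isomerisation needs isomer first, and its rate constant is smaller than the forward one by the factor 8.7 at the reference temperature, so in Thursday's its constants matter little. The constants of the tris adduct act on double product, not directly on single product, so in Thursday's they can stay rough.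

Now the numbers, as times at the charged c(coupling partner) = 0.450 M, carried to Thursday's temperature:

feed, substrate to single product: 2.17 h

drain to isomer: 7.78 h

drain to double product, taken as pseudo-first-order: 7.39 h

Both drains are slower than the feed. Call D, the run time divided by each drain time and summed, the drain number. The share of an even feed still standing as single product is S:

D = 0.264

S = (1 − e^(−D))/D = 0.879

Reckoned with the coupling partner falling as it reacts, the feed in Thursday's comes to a conversion of 33.3% of the substrate, so my estimate for Thursday's is 29.3%. I stop there, since the hotter flasks need the back step that this reckoning drops.

The forecast gives 29.3% for Thursday's, 27% for Friday's, 14.6% for Monday's and 18.2% for Wednesday's, and picks Thursday's. Of Thursday's it says “about one third of the substrate converts, and little is lost”.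

The flasks give 29.1% for Thursday's, 26.0% for Friday's, 14.5% for Monday's and 17.9% for Wednesday's. So Thursday's is best, as forecast, by 3 percentage points over Friday's, against a margin of 1.5 points.

Thursday's leads with a drain number of 0.264, of which isomerisation holds 0.129. At Wednesday's temperature that part, which counts the forward step alone, is multiplied by 990, to 128. What temperature does to isomerisation is the largest single effect on the gap between these two flasks: Wednesday's minus Thursday's stands at −11 points, and at 18 points without that effect.

Read Thursday's flask at 4.0 h instead: the drain number becomes 1.06, S becomes 0.618 and the conversion 71.8%, which promises about 44.4% of single product. The neighbour flask gives 41.6%.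

The numbers of this flask were set for the occasion.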